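**Plan**

- Labels: quinolinone A is bonded to Ca, quinolinone B to Cc (their ring atoms C3, C4, O4 carry the letter). Ca bears CH2C(CH3)2OH, Cb is the ring-fusion CH, Cc the O,C-substituted ring-fusion CH, Cq the gem-dimethyl carbon. Ring A = C4A–O4A–Cc–Cb–Ca–C3A, ring B = C4B–O4B–Cq–Cb–Cc–C3B.
- Enabling feature: rings A and B are both annulated through C3 and O4 onto two identical 4-hydroxy-7,8-dimethoxy-1-methylquinolin-2-one units. The ten carbons between them (Cc aldehyde carbon, Cb alpha-carbon, Ca beta-carbon, Cq isopropenyl carbon) make up one 2-isopropenyl-2-enal.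
- Retrosynthesis: the O–Si bond is cut first, then C3A–Ca, C3B–Cc, O4A–Cc and O4B–Cq together, leaving two molecules of the quinolinone and a silyl-protected C10 dienal. The dienal is cut at Cb–Cq (Suzuki–Miyaura) and at Ca=Cb (cross-metathesis), the quinolinone at N–CH3, N–C2 and C4–C4a.
- Forward order: the quinolinone (two steps) and the dienal (four steps) are made separately. In one flask quinolinone A is joined to Ca, ring A closes on Cc (lactol, then substitution by C3B), and ring B closes last (O4B on Cq). Desilylation ends the route.
- Stereochemistry: Ca (S) comes from a chiral primary-amine iminium catalyst. Cb (S) and Cc (R) come from acid equilibration to the cis-fused isomer with H(Ca)/H(Cb) trans. The E geometry of the dienal comes from a Z alpha-iodoenal by stereoretentive coupling.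

Key step: step 7

Assumption: one pseudo-enantiomer of the primary amine (quinidine- or quinine-derived) is taken to deliver the Ca (S) configuration; the one that does so is assigned from the product of a test run of step 7.

**Route**

Step 1
Reactants: 1 2,3-dimethoxyaniline
Product: 2 2,3-dimethoxy-N-methylaniline
Conditions: (CH2O)n, NaOMe, MeOH, 65 °C; then NaBH4, 65 °C
Reagents that add atoms: formaldehyde (as paraformaldehyde), C=O
Why: Reductive amination run as a one-pot mono-N-methylation, in which the aniline and formaldehyde give the N-(methoxymethyl)amine (a masked imine) under NaOMe and NaBH4 reduces it to the secondary amine without a second alkylation.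

Step 2
Reactants: 2 2,3-dimethoxy-N-methylaniline; 3 Meldrum's acid (2,2-dimethyl-1,3-dioxane-4,6-dione)
Product: 5 4-hydroxy-7,8-dimethoxy-1-methylquinolin-2(1H)-one, via malonamic acid 4 (not isolated)
Conditions: neat, 90 °C; then Eaton's reagent (P2O5 in MeSO3H) as solvent, 70 °C
Reagents that add atoms: none
Why: N-Acylation by ring opening of Meldrum's acid (acetone lost) followed by intramolecular Friedel–Crafts acylation in Eaton's reagent at the only free ortho position, which is para to the 3-methoxy group, should give the 4-hydroxyquinolinone after enolisation.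

Step 3
Reactants: 6 2-methylpent-4-en-2-ol
Product: 7 tert-butyl(dimethyl)[(2-methylpent-4-en-2-yl)oxy]silane
Conditions: TBSOTf, 2,6-lutidine, CH2Cl2, 0 to 25 °C
Reagents that add atoms: tert-butyldimethylsilyl trifluoromethanesulfonate, CC(C)(C)[Si](C)(C)OS(=O)(=O)C(F)(F)F
Why: Standard silylation of a tertiary alcohol with a silyl triflate and a hindered pyridine base; the tert-butyldimethylsilyl ether is chosen because it should outlast the sulfonic acid of step 7.

Step 4
Reactants: 7 tert-butyl(dimethyl)[(2-methylpent-4-en-2-yl)oxy]silane; 8 (E)-but-2-enal (excess)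
Product: 9 (E)-5-[(tert-butyldimethylsilyl)oxy]-5-methylhex-2-enal
Conditions: second-generation Hoveyda–Grubbs catalyst (3 mol %), CH2Cl2, 40 °C
Reagents that add atoms: none
Why: Olefin cross-metathesis of a terminal alkene with an excess of an electron-poor enal, driven by loss of propene, should give the E enal under thermodynamic control.

Step 5
Reactants: 9 (E)-5-[(tert-butyldimethylsilyl)oxy]-5-methylhex-2-enal
Product: 10 (Z)-5-[(tert-butyldimethylsilyl)oxy]-2-iodo-5-methylhex-2-enal
Conditions: I2, K2CO3, DMAP (20 mol %), THF/H2O, 25 °C
Reagents that add atoms: iodine, II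
Why: Nucleophile-catalysed alpha-iodination of an enal (Morita–Baylis–Hillman-type sequence of DMAP conjugate addition, enolate iodination and DMAP elimination) should place iodine cis to the beta-substituent, as in the known iodination of crotonaldehyde.

Step 6
Reactants: 10 (Z)-5-[(tert-butyldimethylsilyl)oxy]-2-iodo-5-methylhex-2-enal; 11 4,4,5,5-tetramethyl-2-(prop-1-en-2-yl)-1,3,2-dioxaborolane
Product: 12 (E)-5-[(tert-butyldimethylsilyl)oxy]-5-methyl-2-(prop-1-en-2-yl)hex-2-enal
Conditions: PdCl2(dppf) (5 mol %), K3PO4, THF/H2O, 40 °C
Reagents that add atoms: none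
Why: Suzuki–Miyaura coupling, in which zerovalent palladium inserts into the alkenyl C–I bond and the isopropenyl boronate is transferred with retention of alkene geometry, should turn the Z iodide into the E dienal with CHO trans to the CH2 group.

Step 7
Reactants: 12 (E)-5-[(tert-butyldimethylsilyl)oxy]-5-methyl-2-(prop-1-en-2-yl)hex-2-enal; 5 4-hydroxy-7,8-dimethoxy-1-methylquinolin-2(1H)-one (two equivalents, added in two portions)
Product: 15 tert-butyldimethylsilyl ether of the target, via ring-A lactol 13 (not isolated), via isopropenyl bis-quinolinone 14 (not isolated)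
Conditions: 5 (1.0 equiv), 9-amino-9-deoxy-epi-quinidine or 9-amino-9-deoxy-epi-quinine (20 mol %, the pseudo-enantiomer that furnishes (4S)-13), TFA (40 mol %), CHCl3, 25 °C; then 5 (1.1 equiv), CSA (50 mol %), 25 to 55 °C
Reagents that add atoms: none
Why: Proposed new method: the primary amine condenses with the alpha-branched enal 12 to a chiral iminium ion, C3 of the first molecule of 5 adds to Ca on the face left open by the cinchona scaffold, and after hydrolysis O4A adds to the aldehyde to give lactol 13; the closest known reactions are the amine-catalysed conjugate addition/hemiacetalisation of 4-hydroxycoumarins and 4-hydroxyquinolinones with enals and primary-amine iminium activation of alpha-substituted enals, a combination with a second nucleophile in one flask being new. The sulfonic acid then ionises 13 to the cyclic oxocarbenium ion (in equilibrium with the open aldehyde and, after condensation, with the quinone methide of quinolinone B), and C3 of the second molecule of 5 bonds to Cc to give 14. Ring A thus closes through O4A–Cc by 6-exo-trig attack on the aldehyde carbon and is kept or re-formed by 6-exo-trig oxa-Michael addition to the quinone methide. Ring B closes by Markovnikov hydroalkoxylation on warming, protonation of the isopropenyl group giving the tertiary cation Cq that O4B captures in a 6-exo mode, as in the acid cyclisation of 3-prenyl-4-hydroxyquinolinones; the other order (isopropylidene tautomer, Knoevenagel/oxa-6π closure of ring B, then acid addition of O4A across Cb=Cc) would converge on the same product. Ca is set by the catalyst, whereas Cb (epimerisable through enamine and enol-ether tautomers and through loss and return of its proton next to the Cc cation) and Cc (reversible C–O ionisation) are expected to settle under the acid on the cis-fused isomer with the Ca and Cb substituents trans. No selectivity between the two halves is needed because both nucleophiles are one compound; 1,4- before 1,2-attack is secured by the iminium catalyst and by withholding the second equivalent of 5 and the strong acid until the first addition is complete, O4A is tied to Cc as the lactol before the alkene can be protonated so that only O4B can reach Cq, closure through O4 and not the lactam oxygen gives the more stable 4-alkoxy-2-quinolone under reversible conditions, and the tertiary silyl ether keeps the side-chain oxygen away from Cc.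

Step 8
Reactants: 15 tert-butyldimethylsilyl ether of the target
Product: 16 target CNP0160874.2
Conditions: TBAF, THF, 50 °C
Reagents that add atoms: none
Why: Fluoride-induced Si–O cleavage (desilylation) of the hindered tertiary ether should need only warming, since aryl methyl ethers, lactams and the ring ethers are inert to fluoride and none of the three stereocentres bears an acidic hydrogen.

**Compound list**

1 | 2,3-dimethoxyaniline | COc1cccc(N)c1OC | starting material
2 | 2,3-dimethoxy-N-methylaniline | CNc1cccc(OC)c1OC | intermediate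
3 | Meldrum's acid (2,2-dimethyl-1,3-dioxane-4,6-dione) | CC1(C)OC(=O)CC(=O)O1 | starting material
4 | 3-[(2,3-dimethoxyphenyl)(methyl)amino]-3-oxopropanoic acid (malonamic acid, formed in the flask) | CN(C(=O)CC(=O)O)c1cccc(OC)c1OC | intermediate
5 | 4-hydroxy-7,8-dimethoxy-1-methylquinolin-2(1H)-one | COc1ccc2c(O)cc(=O)n(C)c2c1OC | intermediate
6 | 2-methylpent-4-en-2-ol | C=CCC(C)(C)O | starting material
7 | tert-butyl(dimethyl)[(2-methylpent-4-en-2-yl)oxy]silane | C=CCC(C)(C)O[Si](C)(C)C(C)(C)C | intermediate
8 | (E)-but-2-enal | C/C=C/C=O | starting material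
9 | (E)-5-[(tert-butyldimethylsilyl)oxy]-5-methylhex-2-enal | O=C/C=C/CC(C)(C)O[Si](C)(C)C(C)(C)C | intermediate
10 | (Z)-5-[(tert-butyldimethylsilyl)oxy]-2-iodo-5-methylhex-2-enal | O=C/C(I)=C/CC(C)(C)O[Si](C)(C)C(C)(C)C | intermediate
11 | 4,4,5,5-tetramethyl-2-(prop-1-en-2-yl)-1,3,2-dioxaborolane | CC(=C)B1OC(C)(C)C(C)(C)O1 | starting material
12 | (E)-5-[(tert-butyldimethylsilyl)oxy]-5-methyl-2-(prop-1-en-2-yl)hex-2-enal | O=C/C(=C/CC(C)(C)O[Si](C)(C)C(C)(C)C)C(C)=C | intermediate
13 | ring-A lactol (formed in the flask): (4S)-4-{2-[(tert-butyldimethylsilyl)oxy]-2-methylpropyl}-2-hydroxy-7,8-dimethoxy-6-methyl-3-(prop-1-en-2-yl)-2,3,4,6-tetrahydro-5H-pyrano[3,2-c]quinolin-5-one; Ca (S), Cb and Cc as mixtures | COc1ccc2c3c(c(=O)n(C)c2c1OC)[C@@H](CC(C)(C)O[Si](C)(C)C(C)(C)C)C(C(C)=C)C(O)O3 | intermediate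
14 | isopropenyl bis-quinolinone (formed in the flask): (2R,3R,4S)-4-{2-[(tert-butyldimethylsilyl)oxy]-2-methylpropyl}-2-(4-hydroxy-7,8-dimethoxy-1-methyl-2-oxo-1,2-dihydroquinolin-3-yl)-7,8-dimethoxy-6-methyl-3-(prop-1-en-2-yl)-2,3,4,6-tetrahydro-5H-pyrano[3,2-c]quinolin-5-one; same spatial arrangement at Ca, Cb, Cc as in 15 | COc1ccc2c3c(c(=O)n(C)c2c1OC)[C@@H](CC(C)(C)O[Si](C)(C)C(C)(C)C)[C@H](C(C)=C)[C@@H](O3)c2c(O)c3ccc(OC)c(OC)c3n(C)c2=O | intermediate
15 | tert-butyldimethylsilyl ether of the target: as 16 but with CH2C(CH3)2OSi(CH3)2C(CH3)3 on Ca; Ca (S), Cb (S), Cc (R) | COc1ccc2c3c(c(=O)n(C)c2c1OC)[C@@H](CC(C)(C)O[Si](C)(C)C(C)(C)C)[C@H]1[C@@H](O3)c2c(c3ccc(OC)c(OC)c3n(C)c2=O)OC1(C)C | intermediate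
16 | target CNP0160874.2: two 7,8-dimethoxy-1-methylquinolin-2(1H)-one units joined by the cis-fused bis-pyran (ring A C4A–O4A–Cc–Cb–Ca–C3A, ring B C4B–O4B–Cq(CH3)2–Cb–Cc–C3B); Ca bears CH2C(CH3)2OH; Ca (S), Cb (S), Cc (R); H on Ca trans to H on Cb, H on Cb cis to H on Cc | COc1ccc2c3c(c(=O)n(C)c2c1OC)[C@@H](CC(C)(C)O)[C@H]1[C@@H](O3)c2c(c3ccc(OC)c(OC)c3n(C)c2=O)OC1(C)C | target

**Step count and risks**

Total step count: 8. Longest linear sequence: 6 steps (6 → 7 → 9 → 10 → 12 → 15 → 16).

Steps most likely to fail:

1. Step 7 (proposed new method).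
   - What may go wrong: iminium formation from the hindered, alpha-branched enal may be slow, so that uncatalysed 1,2-attack (Knoevenagel condensation and oxa-6π closure onto Ca) enters the cascade and erodes the enantioselectivity at Ca. The Cc cation may be intercepted by a third quinolinone instead of O4A. Cb and Cc may equilibrate to another diastereomer. The silyl group may be lost before ring closure.
   - Fallback (known chemistry), setting out from 7 and 5 and returning at 15: ozonolysis of 7 (O3, CH2Cl2, −78 °C; PPh3) would give 3-[(tert-butyldimethylsilyl)oxy]-3-methylbutanal F1. In parallel, 5 and commercial 3-methylbut-2-enal with ethylenediammonium diacetate in toluene at 80 °C would give, by Knoevenagel condensation and oxa-6π electrocyclisation (formal [3+3] annulation), 7,8-dimethoxy-2,2,6-trimethyl-2,6-dihydro-5H-pyrano[3,2-c]quinolin-5-one F2, which already holds ring B with a Cb=Cc double bond. Heating 5, F1 and F2 with the same catalyst would then run a domino Knoevenagel/hetero-Diels–Alder reaction. The transient 3-{3-[(tert-butyldimethylsilyl)oxy]-3-methylbutylidene}-7,8-dimethoxy-1-methylquinoline-2,4(1H,3H)-dione F3 would act as the 1-oxadiene and add across Cb=Cc of F2 (Cb to Ca, O4A to Cc; suprafacial, hence cis ring fusion), closing ring A. The cycloadduct with H(Ca)/H(Cb) trans would be separated from its diastereomer and would be racemic, that is 15 together with the enantiomer of 15 F4. Preparative chromatography on a chiral stationary phase would return 15 to the route.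

2. Step 6.
   - What may go wrong: protodeiodination or base-induced oligomerisation of the alpha-iodoenal under the aqueous basic coupling conditions, and Diels–Alder dimerisation of the cross-conjugated dienal while it is held warm with palladium.
   - Fallback, setting out from 10 and returning at 12, by a detour through the alcohol oxidation level: Luche reduction (NaBH4, CeCl3·7H2O, MeOH, −20 °C) would give (Z)-5-[(tert-butyldimethylsilyl)oxy]-2-iodo-5-methylhex-2-en-1-ol F5, a robust coupling partner. Suzuki–Miyaura coupling with 11 (PdCl2(dppf), K3PO4, THF/H2O, 60 °C) would give (E)-5-[(tert-butyldimethylsilyl)oxy]-5-methyl-2-(prop-1-en-2-yl)hex-2-en-1-ol F6. Allylic oxidation with MnO2 in CH2Cl2 would deliver 12 immediately before use.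

3. Step 5.
   - What may go wrong: conjugate addition of DMAP to the beta-carbon next to the neopentyl-type chain may be too slow, and the base may trigger vinylogous elimination of silanolate from the dienolate before iodination occurs.
   - Fallback, setting out from 9 and returning at 12, by electrophilic addition and elimination instead of nucleophilic catalysis: addition of Br2 (CH2Cl2, −78 °C) would give the racemic anti dibromide (2R*,3S*)-2,3-dibromo-5-[(tert-butyldimethylsilyl)oxy]-5-methylhexanal F7. Et3N at 0 °C would eliminate HBr to give (Z)-2-bromo-5-[(tert-butyldimethylsilyl)oxy]-5-methylhex-2-enal F8, which would be coupled with 11 under the conditions of step 6 to give 12.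

Further compounds
F1 | step 7 | 3-[(tert-butyldimethylsilyl)oxy]-3-methylbutanal | O=CCC(C)(C)O[Si](C)(C)C(C)(C)C
F2 | step 7 | 7,8-dimethoxy-2,2,6-trimethyl-2,6-dihydro-5H-pyrano[3,2-c]quinolin-5-one | COc1ccc2c3c(c(=O)n(C)c2c1OC)C=CC(C)(C)O3
F3 | step 7 | 3-{3-[(tert-butyldimethylsilyl)oxy]-3-methylbutylidene}-7,8-dimethoxy-1-methylquinoline-2,4(1H,3H)-dione (alkene geometry not fixed) | COc1ccc2c(c1OC)N(C)C(=O)C(=CCC(C)(C)O[Si](C)(C)C(C)(C)C)C2=O
F4 | step 7 | enantiomer of 15; Ca (R), Cb (R), Cc (S) | COc1ccc2c3c(c(=O)n(C)c2c1OC)[C@H](CC(C)(C)O[Si](C)(C)C(C)(C)C)[C@@H]1[C@H](O3)c2c(c3ccc(OC)c(OC)c3n(C)c2=O)OC1(C)C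
F5 | step 6 | (Z)-5-[(tert-butyldimethylsilyl)oxy]-2-iodo-5-methylhex-2-en-1-ol | OC/C(I)=C/CC(C)(C)O[Si](C)(C)C(C)(C)C
F6 | step 6 | (E)-5-[(tert-butyldimethylsilyl)oxy]-5-methyl-2-(prop-1-en-2-yl)hex-2-en-1-ol | OC/C(=C/CC(C)(C)O[Si](C)(C)C(C)(C)C)C(C)=C
F7 | step 5 | (2R*,3S*)-2,3-dibromo-5-[(tert-butyldimethylsilyl)oxy]-5-methylhexanal (racemic, one enantiomer drawn) | O=C[C@@H](Br)[C@@H](Br)CC(C)(C)O[Si](C)(C)C(C)(C)C
F8 | step 5 | (Z)-2-bromo-5-[(tert-butyldimethylsilyl)oxy]-5-methylhex-2-enal | O=C/C(Br)=C/CC(C)(C)O[Si](C)(C)C(C)(C)C
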